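The dihydropyran ring of the chroman (O1, C2, C3, C4, C4a, C8a; C4a = C2' and C8a = C3' of the isoflavone B ring) is disconnected to a 3'-O-(1,1-dimethylpropargyl) ether of a fully assembled, benzyl-protected isoflavone. Heating this ether triggers a propargyl Claisen shift, a 1,5-H shift and an oxa-6π electrocyclisation, which forge the C4–C4a bond and the pyran ring in one operation as a 2H-chromene. The cascade exploits that C2' is the only unsubstituted carbon ortho to O3' (C4' carries oxygen) and that C2 is a gem-dimethyl carbon. One final hydrogenation saturates the chromene and removes all benzyl groups. The isoflavone arises by Suzuki coupling.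

Key step: step 7

Remark: the target has no stereocentre and no stereogenic double bond, so it is achiral and the question of a single enantiomer does not arise.

Step 1
Reactants: 1 2,4,6-trihydroxyacetophenone; 2 benzyl bromide
Product: 3 1-[2,4-bis(benzyloxy)-6-hydroxyphenyl]ethan-1-one
Conditions: BnBr (2.1 equiv), K2CO3, DMF, rt
Reagents that add atoms: benzyl bromide, BrCc1ccccc1
Why: Williamson etherification alkylates the 4-OH and one ortho-OH, while the remaining ortho-OH is locked in a hydrogen bond to the acetyl carbonyl and is too weakly nucleophilic to react with two equivalents of benzyl bromide under K2CO3.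

Step 2
Reactants: 3 1-[2,4-bis(benzyloxy)-6-hydroxyphenyl]ethan-1-one; 4 N,N-dimethylformamide dimethyl acetal; 5 iodine
Product: 7 5,7-bis(benzyloxy)-3-iodo-4H-chromen-4-one, via enaminone 6 (not isolated)
Conditions: DMF-DMA, 95 °C; evaporate; then I2, MeOH, rt
Reagents that add atoms: N,N-dimethylformamide dimethyl acetal, COC(OC)N(C)C; iodine, II
Why: Condensation of the methyl ketone with DMF-DMA to the enaminone, followed by iodine-mediated cyclisation (α-iodination, attack of the free phenol on the iminium carbon, loss of dimethylamine), is the standard 3-iodochromone synthesis and leaves benzyl ethers untouched.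

Step 3
Reactants: 8 2-(benzyloxy)-5-bromobenzaldehyde; 9 3-chloroperbenzoic acid (mCPBA)
Product: 11 2-(benzyloxy)-5-bromophenol, via aryl formate 10 (not isolated)
Conditions: mCPBA, CH2Cl2, rt; aq. NaHCO3 wash; then K2CO3 (cat.), MeOH, rt
Reagents that add atoms: 3-chloroperbenzoic acid, OOC(=O)c1cccc(Cl)c1
Why: In this Dakin-type Baeyer–Villiger oxidation the electron-rich ortho-alkoxyaryl group migrates in the Criegee intermediate to give the aryl formate, which mild methanolysis cleaves to the phenol without touching the bromide or the benzyl ether.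

Step 4
Reactants: 11 2-(benzyloxy)-5-bromophenol; 12 bis(pinacolato)diboron
Product: 13 2-(benzyloxy)-5-(4,4,5,5-tetramethyl-1,3,2-dioxaborolan-2-yl)phenol
Conditions: B2pin2, Pd(dppf)Cl2 (cat.), KOAc, 1,4-dioxane, 90 °C
Reagents that add atoms: bis(pinacolato)diboron, CC1(C)OB(OC1(C)C)B1OC(C)(C)C(C)(C)O1
Why: Miyaura borylation (oxidative addition into C–Br, acetate-assisted transmetalation with B2pin2, reductive elimination) gives the aryl pinacol boronate and tolerates a free phenol with the weak base KOAc.

Step 5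
Reactants: 7 5,7-bis(benzyloxy)-3-iodo-4H-chromen-4-one; 13 2-(benzyloxy)-5-(4,4,5,5-tetramethyl-1,3,2-dioxaborolan-2-yl)phenol
Product: 14 5,7-bis(benzyloxy)-3-[4-(benzyloxy)-3-hydroxyphenyl]-4H-chromen-4-one
Conditions: Pd(dppf)Cl2 (cat.), aq. Na2CO3, DME, 80 °C
Reagents that add atoms: none
Why: Suzuki–Miyaura coupling of the reactive 3-iodochromone with the aryl boronate forms the C3–C1' bond of the isoflavone under carbonate conditions that the γ-pyrone, the benzyl ethers and the free phenol tolerate.

Step 6
Reactants: 14 5,7-bis(benzyloxy)-3-[4-(benzyloxy)-3-hydroxyphenyl]-4H-chromen-4-one; 15 3-chloro-3-methylbut-1-yne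
Product: 16 5,7-bis(benzyloxy)-3-{4-(benzyloxy)-3-[(2-methylbut-3-yn-2-yl)oxy]phenyl}-4H-chromen-4-one
Conditions: 3-chloro-3-methylbut-1-yne, DBU, CuCl2·2H2O (cat.), MeCN, 0 °C to rt
Reagents that add atoms: 3-chloro-3-methylbut-1-yne, CC(C)(Cl)C#C
Why: Copper-catalysed propargylic etherification (copper acetylide/allenylidene-type electrophile from the tertiary chloride) should take place at the only free hydroxyl, since O5, O7 and O4' are benzylated.

Step 7
Reactants: 16 5,7-bis(benzyloxy)-3-{4-(benzyloxy)-3-[(2-methylbut-3-yn-2-yl)oxy]phenyl}-4H-chromen-4-one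
Product: 20 5,7-bis(benzyloxy)-3-[8-(benzyloxy)-2,2-dimethyl-2H-chromen-5-yl]-4H-chromen-4-one, via allenyl dienone 17 (not isolated), via o-allenylphenol 18 (not isolated), via o-quinone methide 19 (not isolated)
Conditions: PhNEt2 (degassed), 190 °C, Ar
Reagents that add atoms: none
Why: A thermal aromatic propargyl Claisen ([3,3]) shift moves the alkyne terminus from O3' to C2' to give allenyl dienone 17, which enolises to o-allenylphenol 18; a 1,5-hydrogen shift from the phenolic OH to the central allene carbon then gives (Z)-o-quinone methide 19, whose oxa-6π electrocyclisation re-forms the O–CMe2 bond. The closest known reaction type is the thermal rearrangement of aryl 1,1-dimethylpropargyl ethers to 2,2-dimethyl-2H-chromenes, of which this step is a direct application. The pyran ring is closed by a thermally allowed disrotatory 6π electrocyclisation of the 1-oxatriene O=C3'–C2'=CH–CH=CMe2, not by an ionic exo or endo closure. No stereocentre is created, because the sp3 carbon of 17 is lost on enolisation and 20 is achiral. The step needs regioselectivity for C2' over C4' and six-ring over five-ring (benzofuran) closure. The benzyloxy group on C4' makes migration to that carbon unproductive and reversible, the intramolecular hydrogen transfer imposes the Z geometry of 19 required for closure, and the gem-dimethyl group accelerates both the sigmatropic shift and the ring closure.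

Step 8
Reactants: 20 5,7-bis(benzyloxy)-3-[8-(benzyloxy)-2,2-dimethyl-2H-chromen-5-yl]-4H-chromen-4-one
Product: 21 5,7-dihydroxy-3-(8-hydroxy-2,2-dimethyl-3,4-dihydro-2H-chromen-5-yl)-4H-chromen-4-one
Conditions: H2 (1 atm), 10% Pd/C, EtOAc–MeOH, rt
Reagents that add atoms: none
Why: Heterogeneous catalytic hydrogenation saturates the cis-disubstituted styrenic C3=C4 bond of the chromene and hydrogenolyses the three benzyl ethers in one operation, while the C2=C3 bond of the isoflavone, part of a vinylogous ester, is reduced far more slowly so that the reaction can be stopped after four equivalents of hydrogen.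

Compound list
1 | 2,4,6-trihydroxyacetophenone | CC(=O)c1c(O)cc(O)cc1O | starting material
2 | benzyl bromide | BrCc1ccccc1 | starting material
3 | 1-[2,4-bis(benzyloxy)-6-hydroxyphenyl]ethan-1-one | CC(=O)c1c(O)cc(OCc2ccccc2)cc1OCc1ccccc1 | intermediate
4 | N,N-dimethylformamide dimethyl acetal | COC(OC)N(C)C | starting material
5 | iodine | II | starting material
6 | (E)-1-[2,4-bis(benzyloxy)-6-hydroxyphenyl]-3-(dimethylamino)prop-2-en-1-one (enaminone) | CN(C)/C=C/C(=O)c1c(O)cc(OCc2ccccc2)cc1OCc1ccccc1 | intermediate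
7 | 5,7-bis(benzyloxy)-3-iodo-4H-chromen-4-one | O=c1c(I)coc2cc(OCc3ccccc3)cc(OCc3ccccc3)c12 | intermediate
8 | 2-(benzyloxy)-5-bromobenzaldehyde | O=Cc1cc(Br)ccc1OCc1ccccc1 | starting material
9 | 3-chloroperbenzoic acid (mCPBA) | OOC(=O)c1cccc(Cl)c1 | starting material
10 | 2-(benzyloxy)-5-bromophenyl formate (aryl formate) | O=COc1cc(Br)ccc1OCc1ccccc1 | intermediate
11 | 2-(benzyloxy)-5-bromophenol | Oc1cc(Br)ccc1OCc1ccccc1 | intermediate
12 | bis(pinacolato)diboron | CC1(C)OB(OC1(C)C)B1OC(C)(C)C(C)(C)O1 | starting material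
13 | 2-(benzyloxy)-5-(4,4,5,5-tetramethyl-1,3,2-dioxaborolan-2-yl)phenol | CC1(C)OB(OC1(C)C)c1ccc(OCc2ccccc2)c(O)c1 | intermediate
14 | 5,7-bis(benzyloxy)-3-[4-(benzyloxy)-3-hydroxyphenyl]-4H-chromen-4-one | O=c1c(-c2ccc(OCc3ccccc3)c(O)c2)coc2cc(OCc3ccccc3)cc(OCc3ccccc3)c12 | intermediate
15 | 3-chloro-3-methylbut-1-yne | CC(C)(Cl)C#C | starting material
16 | 5,7-bis(benzyloxy)-3-{4-(benzyloxy)-3-[(2-methylbut-3-yn-2-yl)oxy]phenyl}-4H-chromen-4-one | C#CC(C)(C)Oc1cc(-c2coc3cc(OCc4ccccc4)cc(OCc4ccccc4)c3c2=O)ccc1OCc1ccccc1 | intermediate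
17 | 5,7-bis(benzyloxy)-3-[4-(benzyloxy)-6-(3-methylbuta-1,2-dien-1-yl)-5-oxocyclohexa-1,3-dien-1-yl]-4H-chromen-4-one (allenyl dienone, transient racemic sp3 carbon) | CC(C)=C=CC1C(=O)C(OCc2ccccc2)=CC=C1c1coc2cc(OCc3ccccc3)cc(OCc3ccccc3)c2c1=O | intermediate
18 | 5,7-bis(benzyloxy)-3-[4-(benzyloxy)-3-hydroxy-2-(3-methylbuta-1,2-dien-1-yl)phenyl]-4H-chromen-4-one (o-allenylphenol) | CC(C)=C=Cc1c(O)c(OCc2ccccc2)ccc1-c1coc2cc(OCc3ccccc3)cc(OCc3ccccc3)c2c1=O | intermediate
19 | 5,7-bis(benzyloxy)-3-[(Z)-4-(benzyloxy)-6-(3-methylbut-2-en-1-ylidene)-5-oxocyclohexa-1,3-dien-1-yl]-4H-chromen-4-one (o-quinone methide) | CC(C)=C/C=C1\C(=O)C(OCc2ccccc2)=CC=C1c1coc2cc(OCc3ccccc3)cc(OCc3ccccc3)c2c1=O | intermediate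
20 | 5,7-bis(benzyloxy)-3-[8-(benzyloxy)-2,2-dimethyl-2H-chromen-5-yl]-4H-chromen-4-one | CC1(C)C=Cc2c(-c3coc4cc(OCc5ccccc5)cc(OCc5ccccc5)c4c3=O)ccc(OCc3ccccc3)c2O1 | intermediate
21 | 5,7-dihydroxy-3-(8-hydroxy-2,2-dimethyl-3,4-dihydro-2H-chromen-5-yl)-4H-chromen-4-one | CC1(C)CCc2c(-c3coc4cc(O)cc(O)c4c3=O)ccc(O)c2O1 | target

Total step count: 8. Longest linear sequence: 6 steps (1 → 3 → 7 → 14 → 16 → 20 → 21, or equally 8 → 11 → 13 → 14 → 16 → 20 → 21).

Steps most likely to fail

Step 7. The cascade may be diverted at 190 °C before the 1,5-H shift and electrocyclisation, by migration of the propargyl unit to the oxygenated ortho carbon followed by a para shift, by five-ring closure of the allenylphenol, or by thermal degradation of the isoflavone. The fallback sets out from 16 and reaches the chroman oxidation level directly. Lindlar semi-hydrogenation (H2, Pd/CaCO3–Pb, quinoline, EtOAc) should give the 1,1-dimethylallyl ether F1. An aromatic Claisen rearrangement at lower temperature (PhNEt2, about 130 °C) should deliver the 2'-prenyl-3'-phenol F2, again only at C2'. Acid-mediated Markovnikov hydroalkoxylation of the prenyl group by the neighbouring phenol (p-TsOH, toluene, 60 °C) should then close the pyran ring to the tribenzyl chroman F3, still as the last ring. Hydrogenolysis (H2, Pd/C) of F3 rejoins the route at compound 21.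

Step 8. Reduction of the pyrone C2=C3 bond (isoflavanone formation) may compete with the slowest benzyl ether cleavage. The fallback sets out from 20 and separates the two operations without any heterogeneous hydrogenation. BCl3 with pentamethylbenzene in CH2Cl2 at −78 °C should remove the three benzyl groups to give the chromene triol F4. Diimide (2-nitrobenzenesulfonyl hydrazide, Et3N, MeCN, rt) should then reduce only the unpolarised cis-disubstituted chromene double bond, and the fallback rejoins the route at compound 21.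

Step 6. O-Alkylation of the hindered ortho-benzyloxy phenoxide by the tertiary propargylic electrophile may be sluggish, with elimination of the chloride to the enyne consuming the reagent. The fallback sets out from 14 and bypasses the ether altogether. Condensation of 14 with 3-methylbut-2-enal (CC(C)=CC=O) and phenylboronic acid (AcOH cat., toluene, reflux, Dean–Stark) should give the 2-phenyl-4H-1,3,2-benzodioxaborinine F5 by ortho-selective aldol-type C-alkylation at C2'. F5 should fragment thermally to the o-quinone methide, where the fallback rejoins the route at compound 19, which closes to 20 as in step 7.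

Further compounds
F1 | step 7 | 5,7-bis(benzyloxy)-3-{4-(benzyloxy)-3-[(2-methylbut-3-en-2-yl)oxy]phenyl}-4H-chromen-4-one | C=CC(C)(C)Oc1cc(-c2coc3cc(OCc4ccccc4)cc(OCc4ccccc4)c3c2=O)ccc1OCc1ccccc1
F2 | step 7 | 5,7-bis(benzyloxy)-3-[4-(benzyloxy)-3-hydroxy-2-(3-methylbut-2-en-1-yl)phenyl]-4H-chromen-4-one | CC(C)=CCc1c(O)c(OCc2ccccc2)ccc1-c1coc2cc(OCc3ccccc3)cc(OCc3ccccc3)c2c1=O
F3 | step 7 | 5,7-bis(benzyloxy)-3-[8-(benzyloxy)-2,2-dimethyl-3,4-dihydro-2H-chromen-5-yl]-4H-chromen-4-one | CC1(C)CCc2c(-c3coc4cc(OCc5ccccc5)cc(OCc5ccccc5)c4c3=O)ccc(OCc3ccccc3)c2O1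
F4 | step 8 | 5,7-dihydroxy-3-(8-hydroxy-2,2-dimethyl-2H-chromen-5-yl)-4H-chromen-4-one | CC1(C)C=Cc2c(-c3coc4cc(O)cc(O)c4c3=O)ccc(O)c2O1
F5 | step 6 | 5,7-bis(benzyloxy)-3-[8-(benzyloxy)-4-(2-methylprop-1-en-1-yl)-2-phenyl-4H-1,3,2-benzodioxaborinin-5-yl]-4H-chromen-4-one | CC(C)=CC1OB(c2ccccc2)Oc2c(OCc3ccccc3)ccc(-c3coc4cc(OCc5ccccc5)cc(OCc5ccccc5)c4c3=O)c21
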